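## Retrosynthetic overview

- The quinone methide is the dehydrated form of a bis(4-hydroxyphenyl)carbinol on C1 of ring A, so the last C–C bond is an arylmagnesium addition to an aryl ketone on C1. The C6 diarylalkyne comes from Sonogashira coupling of a terminal alkyne, made by one-carbon homologation of a C6 aldehyde.
- The ketone carbon on C1 and the aldehyde carbon on C6 are the carbonyl and the OCH2 of a phthalide fused to ring A at C1–C6. One aryllithium opens it, so no triaryl carbinol is present while the alkyne is built.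
- Feature carrying the plan: in ring A (C1 methylidene carbon, C2 ring C, C3–H, C4–H, C5 CH2OH, C6 alkyne) the only two CH carbons, C3 and C4, are neighbours, and the carbons on C1 and C6 are ortho. C3–C4 is therefore acetylene and an ester oxygen can tie the C1 and C6 carbons together, so one rhodium-catalysed [2+2+2] forms ring A and the lactone ring (bonds C1–C6, C2–C3, C4–C5).
- The diyne ester comes from MOM-protected 4-iodoresorcinol (ring C), propiolic acid and monosilylated but-2-yne-1,4-diol.
- Ring order: ring C is bought; ring A and the lactone ring close in the key step; the three 4-oxygenated phenyl rings are attached afterwards.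

Key step: step 5

## Remarks

- Ring A numbering used throughout: C1 carries the future methylidene carbon, C2 ring C, C3 and C4 are CH, C5 carries CH2O, C6 carries the future alkyne.
- All phenols travel as methoxymethyl (MOM) ethers and the C5 alcohol as a TBS ether (TBS = tert-butyldimethylsilyl), so that one acid treatment ends the route. A boron halide demethylation of methyl ethers would also attack the benzylic alcohol and hold the triaryl cation in strong Lewis acid.
- Assumption: compounds 12 and 20 are bought; each is otherwise one MOMCl/iPr2NEt step from the 4-halophenol, as in step 1.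
- The two 4-(methoxymethoxy)phenyl groups on the carbinol carbon are introduced by different organometallic reagents. The aryllithium is used at −78 °C for the mono-addition to the lactone. The arylmagnesium bromide is used for the ketone, where its less nucleophilic magnesium alkoxide is the safer neighbour for the C6 alkyne.
- The target has no stereocentre; compounds 14 and F1 would be racemic.

## Route

Step 1
Reactants: 1 4-iodobenzene-1,3-diol; 2 chloromethyl methyl ether
Product: 3 1-iodo-2,4-bis(methoxymethoxy)benzene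
Conditions: MOMCl (2.6 equiv), iPr2NEt (3 equiv), CH2Cl2, 0 °C to rt
Reagents that add atoms: chloromethyl methyl ether (2), COCCl
Why: Standard O-alkylation of both phenols with the reactive α-chloro ether under amine base (MOM protection), which leaves the aryl iodide untouched.

Step 2
Reactants: 3 1-iodo-2,4-bis(methoxymethoxy)benzene; 4 propiolic acid
Product: 5 3-[2,4-bis(methoxymethoxy)phenyl]prop-2-ynoic acid
Conditions: Pd(PPh3)4 (3 mol %), DBU (2.4 equiv), DMSO, 35 °C; cold aq citric acid to pH 3
Reagents that add atoms: propiolic acid (4), C#CC(=O)O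
Why: Copper-free Sonogashira coupling of an aryl iodide with propiolic acid as its DBU carboxylate, run below the temperature at which the arylpropiolate decarboxylates.

Step 3
Reactants: 6 but-2-yne-1,4-diol; 7 tert-butyldimethylsilyl chloride
Product: 8 4-[(tert-butyldimethylsilyl)oxy]but-2-yn-1-ol
Conditions: diol (3 equiv), TBSCl (1 equiv), imidazole (1.1 equiv), DMF, 0 °C to rt
Reagents that add atoms: tert-butyldimethylsilyl chloride (7), CC(C)(C)[Si](C)(C)Cl
Why: Statistical mono-silylation of a symmetrical diol used in excess, from which the water-soluble diol and the non-polar bis-silyl ether are easily separated.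

Step 4
Reactants: 5 3-[2,4-bis(methoxymethoxy)phenyl]prop-2-ynoic acid; 8 4-[(tert-butyldimethylsilyl)oxy]but-2-yn-1-ol
Product: 9 4-[(tert-butyldimethylsilyl)oxy]but-2-yn-1-yl 3-[2,4-bis(methoxymethoxy)phenyl]prop-2-ynoate
Conditions: DCC (1.1 equiv), DMAP (0.1 equiv), CH2Cl2, −20 to 0 °C
Reagents that add atoms: 4-[(tert-butyldimethylsilyl)oxy]but-2-yn-1-ol (8), OCC#CCO[Si](C)(C)C(C)(C)C
Why: Steglich esterification, in which DMAP passes the activated acyl group to the primary propargylic alcohol faster than the cold arylpropiolic acid can self-condense.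

Step 5
Reactants: 9 4-[(tert-butyldimethylsilyl)oxy]but-2-yn-1-yl 3-[2,4-bis(methoxymethoxy)phenyl]prop-2-ynoate; 10 acetylene
Product: 11 7-[2,4-bis(methoxymethoxy)phenyl]-4-{[(tert-butyldimethylsilyl)oxy]methyl}isobenzofuran-1(3H)-one
Conditions: RhCl(PPh3)3 (10 mol %), acetylene (1 atm), toluene, 60 °C, 9 added over 6 h by syringe pump
Reagents that add atoms: acetylene (10), C#C
Why: Monovalent rhodium binds both alkynes of 9 and couples them oxidatively to a rhodacyclopentadiene of trivalent rhodium, which makes bond C1–C6 and so closes the five-membered lactone ring; acetylene then inserts into a Rh–C bond and reductive elimination closes six-membered ring A (bonds C2–C3 and C4–C5), returning monovalent rhodium. The closest known reaction type is the rhodium-catalysed [2+2+2] cyclotrimerization of ester-tethered 1,6-diynes with monoalkynes to phthalides, for which RhCl(PPh3)3 and acetylene gas are established. Both rings close by annulation on the metal: the lactone ring through the intramolecular C–C coupling enforced by the ester tether, ring A through the formal [2+2+2] union of the resulting diene unit with the two acetylene carbons. No stereocentre is formed. The step needs cross-selectivity (diyne with acetylene, not diyne with diyne) but no regiocontrol, because the tether fixes the order C2–C1–C6–C5 and acetylene is symmetrical; slow addition of 9 into acetylene-saturated solution keeps the diyne concentration low. The electron-poor ynoate aids the oxidative coupling, and gentle heating offsets the preference of the ester for the s-trans conformer that holds the two alkynes apart.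

Step 6
Reactants: 11 7-[2,4-bis(methoxymethoxy)phenyl]-4-{[(tert-butyldimethylsilyl)oxy]methyl}isobenzofuran-1(3H)-one; 12 1-bromo-4-(methoxymethoxy)benzene
Product: 15 {6-[2,4-bis(methoxymethoxy)phenyl]-3-{[(tert-butyldimethylsilyl)oxy]methyl}-2-(hydroxymethyl)phenyl}[4-(methoxymethoxy)phenyl]methanone, via 4-(methoxymethoxy)phenyllithium 13 (not isolated), via cyclic lithium hemiketal alkoxide 14 (not isolated)
Conditions: 12, n-BuLi (1.15 equiv each), THF, −78 °C; cannulated into 11, THF, −78 °C; sat. aq NH4Cl at −78 °C, neutral work-up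
Reagents that add atoms: 1-bromo-4-(methoxymethoxy)benzene (12), COCOc1ccc(Br)cc1, delivered as its aryllithium 13, [Li]c1ccc(OCOC)cc1
Why: Bromine–lithium exchange followed by 1,2-addition of one aryllithium to the lactone carbonyl; the cyclic lithium hemiketal alkoxide 14 does not collapse at −78 °C, which prevents a second addition, and the neutral quench should give hydroxy ketone 15 (in equilibrium with its ring-closed hemiketal tautomer).

Step 7
Reactants: 15 {6-[2,4-bis(methoxymethoxy)phenyl]-3-{[(tert-butyldimethylsilyl)oxy]methyl}-2-(hydroxymethyl)phenyl}[4-(methoxymethoxy)phenyl]methanone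
Product: 16 3-[2,4-bis(methoxymethoxy)phenyl]-6-{[(tert-butyldimethylsilyl)oxy]methyl}-2-[4-(methoxymethoxy)benzoyl]benzaldehyde
Conditions: Dess–Martin periodinane (1.3 equiv), NaHCO3 (5 equiv), CH2Cl2, 0 °C to rt
Reagents that add atoms: none
Why: Dess–Martin oxidation of the primary benzylic alcohol through the open hydroxy ketone form, buffered so that the hemiketal tautomer is not dehydrated to an isobenzofuran and the MOM and TBS ethers are not touched.

Step 8
Reactants: 16 3-[2,4-bis(methoxymethoxy)phenyl]-6-{[(tert-butyldimethylsilyl)oxy]methyl}-2-[4-(methoxymethoxy)benzoyl]benzaldehyde; 17 dimethyl (1-diazo-2-oxopropyl)phosphonate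
Product: 19 {6-[2,4-bis(methoxymethoxy)phenyl]-3-{[(tert-butyldimethylsilyl)oxy]methyl}-2-ethynylphenyl}[4-(methoxymethoxy)phenyl]methanone, via dimethyl (diazomethyl)phosphonate 18 (not isolated)
Conditions: 17 (1.5 equiv), K2CO3 (2.5 equiv), MeOH/THF, 0 °C to rt
Reagents that add atoms: dimethyl (1-diazo-2-oxopropyl)phosphonate (17), COP(=O)(OC)C(=[N+]=[N-])C(C)=O
Why: Ohira–Bestmann (Seyferth–Gilbert) homologation, in which methanolysis of 17 releases the anion of 18 that adds to the aldehyde far faster than to the hindered, non-enolizable diaryl ketone, and loss of dimethyl phosphate and N2 with a 1,2-hydrogen shift gives the terminal alkyne.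

Step 9
Reactants: 19 {6-[2,4-bis(methoxymethoxy)phenyl]-3-{[(tert-butyldimethylsilyl)oxy]methyl}-2-ethynylphenyl}[4-(methoxymethoxy)phenyl]methanone; 20 1-iodo-4-(methoxymethoxy)benzene
Product: 21 {6-[2,4-bis(methoxymethoxy)phenyl]-3-{[(tert-butyldimethylsilyl)oxy]methyl}-2-{[4-(methoxymethoxy)phenyl]ethynyl}phenyl}[4-(methoxymethoxy)phenyl]methanone
Conditions: PdCl2(PPh3)2 (5 mol %), CuI (5 mol %), Et3N/THF (1:1), degassed, 45 °C
Reagents that add atoms: 1-iodo-4-(methoxymethoxy)benzene (20), COCOc1ccc(I)cc1
Why: Sonogashira coupling of a terminal arylalkyne with an aryl iodide, to which the ketone, the acetals and the silyl ether are spectators.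

Step 10
Reactants: 21 {6-[2,4-bis(methoxymethoxy)phenyl]-3-{[(tert-butyldimethylsilyl)oxy]methyl}-2-{[4-(methoxymethoxy)phenyl]ethynyl}phenyl}[4-(methoxymethoxy)phenyl]methanone; 12 1-bromo-4-(methoxymethoxy)benzene
Product: 23 {6-[2,4-bis(methoxymethoxy)phenyl]-3-{[(tert-butyldimethylsilyl)oxy]methyl}-2-{[4-(methoxymethoxy)phenyl]ethynyl}phenyl}bis[4-(methoxymethoxy)phenyl]methanol, via 4-(methoxymethoxy)phenylmagnesium bromide 22 (not isolated)
Conditions: 12 (3 equiv), Mg turnings (3.3 equiv), I2 (cat.), THF, 45 °C; then 21 in THF, 0 °C to rt; sat. aq NH4Cl at 0 °C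
Reagents that add atoms: 1-bromo-4-(methoxymethoxy)benzene (12), COCOc1ccc(Br)cc1, delivered as its Grignard reagent 22, COCOc1ccc([Mg]Br)cc1
Why: Magnesium insertion into the aryl bromide followed by Grignard 1,2-addition to a diaryl ketone that can be neither enolized nor reduced by an aryl nucleophile; the slim alkynyl group on C6 leaves the carbonyl accessible, and the bromomagnesium alkoxide is too weakly nucleophilic to add to the neighbouring alkyne before the cold quench.

Step 11
Reactants: 23 {6-[2,4-bis(methoxymethoxy)phenyl]-3-{[(tert-butyldimethylsilyl)oxy]methyl}-2-{[4-(methoxymethoxy)phenyl]ethynyl}phenyl}bis[4-(methoxymethoxy)phenyl]methanol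
Product: 25 selaginellin F, via deprotected triarylmethanol 24 (not isolated)
Conditions: conc. aq HCl (excess), MeOH/THF (4:1), 40 °C; then aq NaHCO3 to pH 6–7
Reagents that add atoms: none
Why: Acid-catalysed cleavage of the five MOM acetals and the silyl ether (global deprotection) gives hexol 24, whose bis(4-hydroxyphenyl)carbinol ionizes and loses water to the conjugated quinone methide (fuchsone formation), the two 4-hydroxyphenyl groups being equivalent.

## Compound list

1 | 4-iodobenzene-1,3-diol (4-iodoresorcinol) | Oc1ccc(I)c(O)c1 | starting material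
2 | chloromethyl methyl ether (MOMCl) | COCCl | starting material
3 | 1-iodo-2,4-bis(methoxymethoxy)benzene | COCOc1ccc(I)c(OCOC)c1 | intermediate
4 | propiolic acid | C#CC(=O)O | starting material
5 | 3-[2,4-bis(methoxymethoxy)phenyl]prop-2-ynoic acid | COCOc1ccc(C#CC(=O)O)c(OCOC)c1 | intermediate
6 | but-2-yne-1,4-diol | OCC#CCO | starting material
7 | tert-butyldimethylsilyl chloride | CC(C)(C)[Si](C)(C)Cl | starting material
8 | 4-[(tert-butyldimethylsilyl)oxy]but-2-yn-1-ol | OCC#CCO[Si](C)(C)C(C)(C)C | intermediate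
9 | 4-[(tert-butyldimethylsilyl)oxy]but-2-yn-1-yl 3-[2,4-bis(methoxymethoxy)phenyl]prop-2-ynoate (ester-tethered 1,6-diyne) | COCOc1ccc(C#CC(=O)OCC#CCO[Si](C)(C)C(C)(C)C)c(OCOC)c1 | intermediate
10 | acetylene | C#C | starting material
11 | 7-[2,4-bis(methoxymethoxy)phenyl]-4-{[(tert-butyldimethylsilyl)oxy]methyl}isobenzofuran-1(3H)-one (ring A fused to the lactone) | COCOc1ccc(-c2ccc(CO[Si](C)(C)C(C)(C)C)c3c2C(=O)OC3)c(OCOC)c1 | intermediate
12 | 1-bromo-4-(methoxymethoxy)benzene | COCOc1ccc(Br)cc1 | starting material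
13 | 4-(methoxymethoxy)phenyllithium | [Li]c1ccc(OCOC)cc1 | intermediate
14 | lithium 7-[2,4-bis(methoxymethoxy)phenyl]-4-{[(tert-butyldimethylsilyl)oxy]methyl}-1-[4-(methoxymethoxy)phenyl]-1,3-dihydroisobenzofuran-1-olate (cyclic hemiketal alkoxide, racemic) | [Li]OC1(c2ccc(OCOC)cc2)OCc2c(CO[Si](C)(C)C(C)(C)C)ccc(-c3ccc(OCOC)cc3OCOC)c21 | intermediate
15 | {6-[2,4-bis(methoxymethoxy)phenyl]-3-{[(tert-butyldimethylsilyl)oxy]methyl}-2-(hydroxymethyl)phenyl}[4-(methoxymethoxy)phenyl]methanone (ring A: C1 aroyl, C6 CH2OH) | COCOc1ccc(cc1)C(=O)c1c(-c2ccc(OCOC)cc2OCOC)ccc(CO[Si](C)(C)C(C)(C)C)c1CO | intermediate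
16 | 3-[2,4-bis(methoxymethoxy)phenyl]-6-{[(tert-butyldimethylsilyl)oxy]methyl}-2-[4-(methoxymethoxy)benzoyl]benzaldehyde | COCOc1ccc(cc1)C(=O)c1c(-c2ccc(OCOC)cc2OCOC)ccc(CO[Si](C)(C)C(C)(C)C)c1C=O | intermediate
17 | dimethyl (1-diazo-2-oxopropyl)phosphonate (Ohira–Bestmann reagent) | COP(=O)(OC)C(=[N+]=[N-])C(C)=O | starting material
18 | dimethyl (diazomethyl)phosphonate | COP(=O)(OC)C=[N+]=[N-] | intermediate
19 | {6-[2,4-bis(methoxymethoxy)phenyl]-3-{[(tert-butyldimethylsilyl)oxy]methyl}-2-ethynylphenyl}[4-(methoxymethoxy)phenyl]methanone | COCOc1ccc(cc1)C(=O)c1c(-c2ccc(OCOC)cc2OCOC)ccc(CO[Si](C)(C)C(C)(C)C)c1C#C | intermediate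
20 | 1-iodo-4-(methoxymethoxy)benzene | COCOc1ccc(I)cc1 | starting material
21 | {6-[2,4-bis(methoxymethoxy)phenyl]-3-{[(tert-butyldimethylsilyl)oxy]methyl}-2-{[4-(methoxymethoxy)phenyl]ethynyl}phenyl}[4-(methoxymethoxy)phenyl]methanone | COCOc1ccc(cc1)C(=O)c1c(-c2ccc(OCOC)cc2OCOC)ccc(CO[Si](C)(C)C(C)(C)C)c1C#Cc1ccc(OCOC)cc1 | intermediate
22 | 4-(methoxymethoxy)phenylmagnesium bromide | COCOc1ccc([Mg]Br)cc1 | intermediate
23 | {6-[2,4-bis(methoxymethoxy)phenyl]-3-{[(tert-butyldimethylsilyl)oxy]methyl}-2-{[4-(methoxymethoxy)phenyl]ethynyl}phenyl}bis[4-(methoxymethoxy)phenyl]methanol | COCOc1ccc(cc1)C(O)(c1ccc(OCOC)cc1)c1c(-c2ccc(OCOC)cc2OCOC)ccc(CO[Si](C)(C)C(C)(C)C)c1C#Cc1ccc(OCOC)cc1 | intermediate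
24 | {6-(2,4-dihydroxyphenyl)-3-(hydroxymethyl)-2-[(4-hydroxyphenyl)ethynyl]phenyl}bis(4-hydroxyphenyl)methanol | OCc1ccc(-c2ccc(O)cc2O)c(C(O)(c2ccc(O)cc2)c2ccc(O)cc2)c1C#Cc1ccc(O)cc1 | intermediate
25 | selaginellin F, 4-{[6-(2,4-dihydroxyphenyl)-3-(hydroxymethyl)-2-[(4-hydroxyphenyl)ethynyl]phenyl](4-hydroxyphenyl)methylidene}cyclohexa-2,5-dien-1-one | O=C1C=CC(=C(c2ccc(O)cc2)c2c(-c3ccc(O)cc3O)ccc(CO)c2C#Cc2ccc(O)cc2)C=C1 | target

## Step count and risks

Total step count: 11 steps.
Longest linear sequence: 10 steps (1, 2, 4, 5, 6, 7, 8, 9, 10, 11); step 3 is a one-step side branch.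

Steps most likely to fail:

1. Step 5. Oxidative coupling of the doubly internal, ester-tethered diyne on the neutral chloride complex may be too slow: the ester prefers the s-trans conformer and the aryl group is ortho-substituted. Acetylene self-trimerization and diyne dimerization would then take over. The fallback sets out from 9 and replaces the gas by a liquid two-carbon partner that reacts as an alkene. With [Rh(cod)2]BF4/rac-BINAP (cationic monovalent rhodium) in 1,2-dichloroethane at rt to 60 °C, 9 and vinyl acetate should undergo [2+2+2] cycloaddition to 7-[2,4-bis(methoxymethoxy)phenyl]-4-{[(tert-butyldimethylsilyl)oxy]methyl}-1-oxo-1,3,5,6-tetrahydroisobenzofuran-5-yl acetate F1 (drawn as one of the two possible regioisomers; both converge). F1 should lose acetic acid in the flask and aromatize, so the route is rejoined at 11.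

2. Step 11. The doubly para-oxygenated triaryl cation must persist in acid for as long as five acetals take to cleave. It may be trapped inside the molecule: by the C2' oxygen of ring C to a benzo[c]chromene, by C6' of ring C to a fluorene, or through hydroxyl addition to the alkyne. The deprotection may also stall part-way. The fallback sets out from 21 and moves the acid treatment to the ketone stage, where no such cation exists:
   - HCl/MeOH should give the pentahydroxy ketone [6-(2,4-dihydroxyphenyl)-3-(hydroxymethyl)-2-[(4-hydroxyphenyl)ethynyl]phenyl](4-hydroxyphenyl)methanone F4.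
   - TBSCl/imidazole/DMF should give its penta-TBS ether F5.
   - {4-[(tert-butyldimethylsilyl)oxy]phenyl}lithium F6, made from purchased (4-bromophenoxy)(tert-butyl)dimethylsilane and n-BuLi in THF at −78 °C, should add to F5 to give the hexa-TBS triarylmethanol F7.
   - Buffered fluoride (TBAF/AcOH, THF, 0 °C) should then free 24 without strong acid. The route is rejoined at 24, which dehydrates to 25 on mildly acidic work-up.

3. Step 8. In methanolic K2CO3 the 2-aroylbenzaldehyde may be diverted: methoxide addition to the aldehyde followed by hydride transfer to the neighbouring ketone is a Cannizzaro–Tishchenko-type path to a phthalide. The doubly ortho-substituted aldehyde may also react too slowly with the phosphonate anion. The fallback sets out from 16 and avoids alkoxide: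
   - Ramirez olefination (CBr4, PPh3, Et3N, CH2Cl2, 0 °C) should give {6-[2,4-bis(methoxymethoxy)phenyl]-3-{[(tert-butyldimethylsilyl)oxy]methyl}-2-(2,2-dibromoethenyl)phenyl}[4-(methoxymethoxy)phenyl]methanone F2.
   - DBU in DMSO at rt should eliminate HBr to give {6-[2,4-bis(methoxymethoxy)phenyl]-2-(bromoethynyl)-3-{[(tert-butyldimethylsilyl)oxy]methyl}phenyl}[4-(methoxymethoxy)phenyl]methanone F3.
   - Suzuki–Miyaura coupling of F3 with purchased 4-(methoxymethoxy)phenylboronic acid (Pd(PPh3)4, K3PO4, THF/H2O, 50 °C) should give 21 directly. The route is rejoined at 21, and steps 8 and 9 are bypassed.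

## Further compounds

F1 | step 5 | 7-[2,4-bis(methoxymethoxy)phenyl]-4-{[(tert-butyldimethylsilyl)oxy]methyl}-1-oxo-1,3,5,6-tetrahydroisobenzofuran-5-yl acetate (racemic) | COCOc1ccc(C2=C3C(=O)OCC3=C(CO[Si](C)(C)C(C)(C)C)C(OC(C)=O)C2)c(OCOC)c1
F2 | step 8 | {6-[2,4-bis(methoxymethoxy)phenyl]-3-{[(tert-butyldimethylsilyl)oxy]methyl}-2-(2,2-dibromoethenyl)phenyl}[4-(methoxymethoxy)phenyl]methanone | COCOc1ccc(cc1)C(=O)c1c(-c2ccc(OCOC)cc2OCOC)ccc(CO[Si](C)(C)C(C)(C)C)c1C=C(Br)Br
F3 | step 8 | {6-[2,4-bis(methoxymethoxy)phenyl]-2-(bromoethynyl)-3-{[(tert-butyldimethylsilyl)oxy]methyl}phenyl}[4-(methoxymethoxy)phenyl]methanone | COCOc1ccc(cc1)C(=O)c1c(-c2ccc(OCOC)cc2OCOC)ccc(CO[Si](C)(C)C(C)(C)C)c1C#CBr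
F4 | step 11 | [6-(2,4-dihydroxyphenyl)-3-(hydroxymethyl)-2-[(4-hydroxyphenyl)ethynyl]phenyl](4-hydroxyphenyl)methanone | OCc1ccc(-c2ccc(O)cc2O)c(C(=O)c2ccc(O)cc2)c1C#Cc1ccc(O)cc1
F5 | step 11 | [6-{2,4-bis[(tert-butyldimethylsilyl)oxy]phenyl}-3-{[(tert-butyldimethylsilyl)oxy]methyl}-2-({4-[(tert-butyldimethylsilyl)oxy]phenyl}ethynyl)phenyl]{4-[(tert-butyldimethylsilyl)oxy]phenyl}methanone | CC(C)(C)[Si](C)(C)OCc1ccc(-c2ccc(O[Si](C)(C)C(C)(C)C)cc2O[Si](C)(C)C(C)(C)C)c(C(=O)c2ccc(O[Si](C)(C)C(C)(C)C)cc2)c1C#Cc1ccc(O[Si](C)(C)C(C)(C)C)cc1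
F6 | step 11 | {4-[(tert-butyldimethylsilyl)oxy]phenyl}lithium | [Li]c1ccc(O[Si](C)(C)C(C)(C)C)cc1
F7 | step 11 | [6-{2,4-bis[(tert-butyldimethylsilyl)oxy]phenyl}-3-{[(tert-butyldimethylsilyl)oxy]methyl}-2-({4-[(tert-butyldimethylsilyl)oxy]phenyl}ethynyl)phenyl]bis{4-[(tert-butyldimethylsilyl)oxy]phenyl}methanol | CC(C)(C)[Si](C)(C)OCc1ccc(-c2ccc(O[Si](C)(C)C(C)(C)C)cc2O[Si](C)(C)C(C)(C)C)c(C(O)(c2ccc(O[Si](C)(C)C(C)(C)C)cc2)c2ccc(O[Si](C)(C)C(C)(C)C)cc2)c1C#Cc1ccc(O[Si](C)(C)C(C)(C)C)cc1
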